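**Plan**

1. Numbering (germacrane): ring C1 (ketone) to C10 (CHMe, methyl C14); C4 (methyl C15)–C5 is the cis-epoxide, C6 the lactone CH–O, C7=C11 the butenolide alkene, C8 the tiglate carbinol, C12 the lactone carbonyl, C13 the CH2OAc carbon.
2. Retrosynthetic cuts, in order: the C8 tiglate; the epoxide oxygen (back to a 4Z alkene); the C13 acetate and the lactone C12–O bond (back to a C12/C13 diol held as an acetonide); the ring bond C3–C4; then C6–C7, C7–C8 and C7=C11 around the tetrasubstituted alkene.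
3. What makes the ring closure possible: the cis-epoxide maps onto a Z-trisubstituted C4=C5 alkene whose geometry can be fixed in an open-chain C4 alkenyl iodide, and the C1 ketone can carry a vinyl group (C2=C3) as its ketal, so the ten-membered carbocycle can be closed at C3(sp3)–C4(sp2). The symmetric 2,2-dimethyl-1,3-dioxan-5-ylidene unit stands for C11/C12/C13 and leaves no geometry to control at C7=C11.
4. Forward: the C1–C3/C8–C10 piece (from (R)-2-methylsuccinate) is joined at C7–C8 to a C7 carbenoid made from 2,2-dimethyl-1,3-dioxan-5-one; C6 with its propynyl group is added at C7; the alkyne becomes the Z-iodoalkene; the carbocycle closes first (step 15), the butenolide second (step 17), the epoxide last (step 20), followed by tigloylation.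
5. Stereochemistry: C10 from the chiral pool; C8 and C6 from two reagent-controlled oxazaborolidine reductions; 4Z from trans-hydroalumination/iodination; the 4R,5S epoxide by oxygen delivery from the C8 hydroxyl to the inner face of the ring alkene. C6 is labelled 6R while C5 is an alkene carbon and 6S once C5 carries the epoxide oxygen; the spatial arrangement is the same.

Key step: step 15

Assumption: (R)-2-methylsuccinic acid 4-methyl ester (1) is taken as a catalogue compound; it is otherwise the asymmetric hydrogenation product of 4-methyl itaconate.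

**Route**

Step 1
Reactants: 1 (R)-2-methylsuccinic acid 4-methyl ester
Product: 3 methyl (3R)-4-[methoxy(methyl)amino]-3-methyl-4-oxobutanoate, via acyl imidazole 2 (not isolated)
Conditions: CDI (1,1'-carbonyldiimidazole), CH2Cl2, 0 °C to rt; then MeNH(OMe)·HCl, rt
Reagents that add atoms: N,O-dimethylhydroxylamine hydrochloride, CNOC.Cl
Why: Amide formation through the acyl imidazole is a standard non-basic activation that should leave the C10 centre next to the carboxyl untouched and puts the Weinreb amide on the future C1 while the future C8 stays a methyl ester.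

Step 2
Reactants: 3 methyl (3R)-4-[methoxy(methyl)amino]-3-methyl-4-oxobutanoate; 4 vinylmagnesium bromide
Product: 5 methyl (3R)-3-methyl-4-oxohex-5-enoate
Conditions: THF, −78 to −20 °C; inverse quench into cold 1 M HCl
Reagents that add atoms: none
Why: Weinreb ketone synthesis, in which the chelated tetrahedral adduct forms faster at the N-methoxy-N-methyl amide than addition to the methyl ester and survives until the acidic quench, which also keeps the liberated amine from adding to the vinyl ketone.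

Step 3
Reactants: 5 methyl (3R)-3-methyl-4-oxohex-5-enoate
Product: 7 methyl (3R)-3-[2-(2-bromoethyl)-1,3-dioxolan-2-yl]butanoate, via bromo ketone 6 (not isolated)
Conditions: TMSBr, ethylene glycol, CH2Cl2, −20 to 0 °C
Reagents that add atoms: bromotrimethylsilane, C[Si](C)(C)Br; ethylene glycol, OCCO
Why: HBr released from the silyl bromide and the diol adds in conjugate fashion and the β-bromo ketone is ketalised in the same flask while silicon takes up the water, the established detour to a vinyl ketone ketal that avoids alkoxide addition to the enone, and the low temperature is chosen to keep the C10 centre from enolising.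

Step 4
Reactants: 7 methyl (3R)-3-[2-(2-bromoethyl)-1,3-dioxolan-2-yl]butanoate
Product: 8 (3R)-3-[2-(2-bromoethyl)-1,3-dioxolan-2-yl]-N-methoxy-N-methylbutanamide
Conditions: MeNH(OMe)·HCl, i-PrMgCl, THF, −20 °C
Reagents that add atoms: N,O-dimethylhydroxylamine hydrochloride, CNOC.Cl
Why: Aminolysis of a methyl ester by the magnesium amide of N,O-dimethylhydroxylamine is a routine one-step entry to Weinreb amides, and the primary bromide and the ketal are inert to the Grignard base at this temperature.

Step 5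
Reactants: 9 2,2-dimethyl-1,3-dioxan-5-one
Product: 10 5-(dibromomethylidene)-2,2-dimethyl-1,3-dioxane
Conditions: CBr4, PPh3, Zn dust, CH2Cl2, 0 °C to rt
Reagents that add atoms: carbon tetrabromide, BrC(Br)(Br)Br
Why: Dibromo-olefination of the unhindered, electron-poor ketone with Ph3P=CBr2 (first stage of the Corey–Fuchs sequence) should be clean under the acid-free zinc variant, and because both ring arms are identical the new alkene has no geometry to control.

Step 6
Reactants: 10 5-(dibromomethylidene)-2,2-dimethyl-1,3-dioxane; 8 (3R)-3-[2-(2-bromoethyl)-1,3-dioxolan-2-yl]-N-methoxy-N-methylbutanamide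
Product: 12 (4R)-1-bromo-4-[2-(2-bromoethyl)-1,3-dioxolan-2-yl]-1-(2,2-dimethyl-1,3-dioxan-5-ylidene)pentan-2-one, via bromolithium carbenoid 11 (not isolated)
Conditions: n-BuLi (1.0 equiv), THF/Et2O/pentane, −105 °C; then 8, −105 to −78 °C; AcOH quench
Reagents that add atoms: none
Why: Bromine–lithium exchange on a 1,1-dibromoalkene gives a 1-bromo-1-lithioalkene that persists below about −90 °C (rearrangement of this six-ring alkylidene carbenoid to a cycloalkyne is not open to it), and its acylation by the Weinreb amide should stop at the ketone because the chelated adduct collapses only on quenching.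

Step 7
Reactants: 12 (4R)-1-bromo-4-[2-(2-bromoethyl)-1,3-dioxolan-2-yl]-1-(2,2-dimethyl-1,3-dioxan-5-ylidene)pentan-2-one
Product: 13 (2S,4R)-1-bromo-4-[2-(2-bromoethyl)-1,3-dioxolan-2-yl]-1-(2,2-dimethyl-1,3-dioxan-5-ylidene)pentan-2-ol
Conditions: (R)-Me-CBS, i.e. (3aR)-1-methyl-3,3-diphenyltetrahydro-1H,3H-pyrrolo[1,2-c][1,3,2]oxazaborole (0.2 equiv), catecholborane, toluene, −78 °C
Reagents that add atoms: none
Why: Corey–Bakshi–Shibata reduction in which the α-bromoalkenyl group acts as the large substituent and the CH2 chain as the small one, so the (R)-catalyst should give the 8S carbinol under reagent control, independent of the remote C10 centre.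

Step 8
Reactants: 13 (2S,4R)-1-bromo-4-[2-(2-bromoethyl)-1,3-dioxolan-2-yl]-1-(2,2-dimethyl-1,3-dioxan-5-ylidene)pentan-2-ol
Product: 14 tert-butyl{[(2S,4R)-1-bromo-4-[2-(2-bromoethyl)-1,3-dioxolan-2-yl]-1-(2,2-dimethyl-1,3-dioxan-5-ylidene)pentan-2-yl]oxy}dimethylsilane
Conditions: TBSOTf, 2,6-lutidine, CH2Cl2, −78 to 0 °C
Reagents that add atoms: tert-butyldimethylsilyl triflate, CC(C)(C)[Si](C)(C)OS(=O)(=O)C(F)(F)F
Why: Silylation of the hindered secondary alcohol with the silyl triflate is fast under lutidine buffering that both ketals tolerate, and the TBS ether is chosen to outlast the mild acid of step 16 and to fall with the dioxolane in step 19.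

Step 9
Reactants: 14 tert-butyl{[(2S,4R)-1-bromo-4-[2-(2-bromoethyl)-1,3-dioxolan-2-yl]-1-(2,2-dimethyl-1,3-dioxan-5-ylidene)pentan-2-yl]oxy}dimethylsilane
Product: 15 tert-butyl{[(2S,4R)-1-bromo-1-(2,2-dimethyl-1,3-dioxan-5-ylidene)-4-(2-ethenyl-1,3-dioxolan-2-yl)pentan-2-yl]oxy}dimethylsilane
Conditions: KOtBu, THF, 0 °C
Reagents that add atoms: none
Why: E2 dehydrobromination of the primary bromide next to the ketal carbon is the standard unveiling of a vinyl ketal, and it is placed before the second lithiation (which an alkyl bromide would not survive) on a substrate whose alkenyl bromide has no vinylic hydrogen to lose.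

Step 10
Reactants: 16 but-2-ynoic acid
Product: 18 N-methoxy-N-methylbut-2-ynamide, via acyl imidazole 17 (not isolated)
Conditions: CDI (1,1'-carbonyldiimidazole), CH2Cl2, 0 °C to rt; then MeNH(OMe)·HCl, rt
Reagents that add atoms: N,O-dimethylhydroxylamine hydrochloride, CNOC.Cl
Why: The same acyl imidazole amidation as in step 1 turns the alkynoic acid into its Weinreb amide without touching the triple bond.

Step 11
Reactants: 15 tert-butyl{[(2S,4R)-1-bromo-1-(2,2-dimethyl-1,3-dioxan-5-ylidene)-4-(2-ethenyl-1,3-dioxolan-2-yl)pentan-2-yl]oxy}dimethylsilane; 18 N-methoxy-N-methylbut-2-ynamide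
Product: 20 (6S,8R)-6-[(tert-butyldimethylsilyl)oxy]-5-(2,2-dimethyl-1,3-dioxan-5-ylidene)-8-(2-ethenyl-1,3-dioxolan-2-yl)non-2-yn-4-one, via alkenyllithium 19 (not isolated)
Conditions: t-BuLi (2.1 equiv), Et2O, −78 °C; then 18, THF, −78 °C; AcOH quench
Reagents that add atoms: none
Why: Bromine–lithium exchange with two equivalents of t-BuLi gives a 2-lithio allylic silyl ether of the kind that is stable at −78 °C, and its 1,2-addition to the alkynyl Weinreb amide should give the cross-conjugated ynone without over-addition.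

Step 12
Reactants: 20 (6S,8R)-6-[(tert-butyldimethylsilyl)oxy]-5-(2,2-dimethyl-1,3-dioxan-5-ylidene)-8-(2-ethenyl-1,3-dioxolan-2-yl)non-2-yn-4-one
Product: 21 (4R,6S,8R)-6-[(tert-butyldimethylsilyl)oxy]-5-(2,2-dimethyl-1,3-dioxan-5-ylidene)-8-(2-ethenyl-1,3-dioxolan-2-yl)non-2-yn-4-ol
Conditions: (S)-Me-CBS, i.e. (3aS)-1-methyl-3,3-diphenyltetrahydro-1H,3H-pyrrolo[1,2-c][1,3,2]oxazaborole (0.5 equiv), catecholborane, toluene, −78 °C
Reagents that add atoms: none
Why: Corey–Bakshi–Shibata reduction of an alkynyl ketone with the slim propynyl group as the small substituent and the fully substituted alkenyl group as the large one, so the (S)-catalyst should set the C6 carbinol (6R here) under reagent control, while catecholborane at −78 °C leaves the terminal vinyl group alone.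

Step 13
Reactants: 21 (4R,6S,8R)-6-[(tert-butyldimethylsilyl)oxy]-5-(2,2-dimethyl-1,3-dioxan-5-ylidene)-8-(2-ethenyl-1,3-dioxolan-2-yl)non-2-yn-4-ol
Product: 23 (2Z,4R,6S,8R)-6-[(tert-butyldimethylsilyl)oxy]-5-(2,2-dimethyl-1,3-dioxan-5-ylidene)-8-(2-ethenyl-1,3-dioxolan-2-yl)-2-iodonon-2-en-4-ol, via alkenylalanate 22 (not isolated)
Conditions: NaAlH2(OCH2CH2OMe)2 (Red-Al), THF, 0 °C to rt; EtOAc; then I2, −78 to 0 °C
Reagents that add atoms: iodine, II
Why: Alkoxide-directed trans-hydroalumination of the propargylic alcohol puts hydride on C5 and aluminium on C4 in a five-membered alanate, and iodinolysis with retention gives the (Z)-3-iodoallylic alcohol, the established route to such Z-iodoalkenes.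

Step 14
Reactants: 23 (2Z,4R,6S,8R)-6-[(tert-butyldimethylsilyl)oxy]-5-(2,2-dimethyl-1,3-dioxan-5-ylidene)-8-(2-ethenyl-1,3-dioxolan-2-yl)-2-iodonon-2-en-4-ol
Product: 24 triethyl{[(2Z,4R,6S,8R)-6-[(tert-butyldimethylsilyl)oxy]-5-(2,2-dimethyl-1,3-dioxan-5-ylidene)-8-(2-ethenyl-1,3-dioxolan-2-yl)-2-iodonon-2-en-4-yl]oxy}silane
Conditions: TESOTf, 2,6-lutidine, CH2Cl2, −78 °C
Reagents that add atoms: triethylsilyl triflate, CC[Si](CC)(CC)OS(=O)(=O)C(F)(F)F
Why: Routine silylation that keeps the doubly allylic alcohol away from boron and palladium in the next step and installs the most acid-labile group, to be removed together with the acetonide.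

Step 15
Reactants: 24 triethyl{[(2Z,4R,6S,8R)-6-[(tert-butyldimethylsilyl)oxy]-5-(2,2-dimethyl-1,3-dioxan-5-ylidene)-8-(2-ethenyl-1,3-dioxolan-2-yl)-2-iodonon-2-en-4-yl]oxy}silane
Product: 26 (4Z,6R,8S,10R)-8-(tert-butyldimethylsilyloxy)-1,1-(ethylenedioxy)-12,13-(isopropylidenedioxy)-6-(triethylsilyloxy)germacra-4,7(11)-diene, via alkylborane 25 (not isolated)
Conditions: 9-BBN (9-borabicyclo[3.3.1]nonane) dimer, THF, 0 °C to rt; then syringe-pump addition to Pd(dppf)Cl2 (0.2 equiv), AsPh3 (0.4 equiv), Cs2CO3 (3 equiv), degassed DMF/THF/H2O, 40 °C, final concentration about 1 mM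
Reagents that add atoms: none
Why: 9-BBN adds anti-Markovnikov to the only monosubstituted alkene and places boron on C3; oxidative addition of zerovalent palladium into the C4–I bond, base-assisted transfer of the primary alkyl group from the borate to divalent palladium and reductive elimination then form C3–C4 with retention of the alkene geometry. The closest known reaction type is the intramolecular B-alkyl Suzuki–Miyaura coupling of an alkyl-9-BBN with an alkenyl iodide used for macrocyclic ring closure. The one ring formed, the ten-membered carbocycle, closes end to end by C(sp3)–C(sp2) reductive elimination from an eleven-membered alkyl(alkenyl)palladacycle, which leaves C4=C5 inside the ring. No stereocentre is created: the Z geometry is that of the iodoalkene, and C6, C8 and C10 are spectators. The step needs three selectivities: hydroboration of the vinyl group only (secured by the bulk of 9-BBN against the tetrasubstituted C7=C11 and the trisubstituted iodoalkene), ring closure over oligomerisation (slow addition at high dilution, helped by the turn that the planar tetrasubstituted alkene and the cis C4=C5 unit impose on the chain), and coupling over β-hydride elimination (the wide-bite-angle dppf ligand). All oxygen functions are ethers or ketals at this stage, so there is no allylic ester that zerovalent palladium could ionise.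

Step 16
Reactants: 26 (4Z,6R,8S,10R)-8-(tert-butyldimethylsilyloxy)-1,1-(ethylenedioxy)-12,13-(isopropylidenedioxy)-6-(triethylsilyloxy)germacra-4,7(11)-diene
Product: 27 (4Z,6R,8S,10R)-8-(tert-butyldimethylsilyloxy)-1,1-(ethylenedioxy)germacra-4,7(11)-diene-6,12,13-triol
Conditions: pyridinium p-toluenesulfonate (PPTS, 0.2 equiv), MeOH, 0 °C to rt
Reagents that add atoms: none
Why: Mild acid methanolysis removes the TES ether and the 1,3-dioxane acetonide, the two most labile groups, while the secondary TBS ether and the hindered dioxolane should stay, and the weak acid is chosen because the freed C6 alcohol is doubly allylic.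

Step 17
Reactants: 27 (4Z,6R,8S,10R)-8-(tert-butyldimethylsilyloxy)-1,1-(ethylenedioxy)germacra-4,7(11)-diene-6,12,13-triol
Product: 30 (4Z,6R,8S,10R)-8-(tert-butyldimethylsilyloxy)-1,1-(ethylenedioxy)-13-hydroxygermacra-4,7(11)-dien-12,6-olide, via hydroxy enal 28 (not isolated), via lactol 29 (not isolated)
Conditions: TEMPO (2,2,6,6-tetramethylpiperidin-1-oxyl, 0.2 equiv), PhI(OAc)2 (2.2 equiv), CH2Cl2, 0 °C to rt
Reagents that add atoms: none
Why: TEMPO-mediated oxidative lactonisation of a 1,4-diol, in which the oxoammonium salt prefers primary alcohols and only the C12 aldehyde has a cis hydroxyl (at C6) to close a five-membered lactol that is oxidised on to the butenolide, while the limited oxidant and the shielding of the C13 alcohol by the neighbouring C8 silyl ether are meant to leave C13 as the alcohol.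

Step 18
Reactants: 30 (4Z,6R,8S,10R)-8-(tert-butyldimethylsilyloxy)-1,1-(ethylenedioxy)-13-hydroxygermacra-4,7(11)-dien-12,6-olide
Product: 31 (4Z,6R,8S,10R)-13-acetoxy-8-(tert-butyldimethylsilyloxy)-1,1-(ethylenedioxy)germacra-4,7(11)-dien-12,6-olide
Conditions: Ac2O, pyridine, 4-(dimethylamino)pyridine (DMAP, cat.), CH2Cl2, 0 °C
Reagents that add atoms: acetic anhydride, CC(=O)OC(C)=O
Why: Standard acetylation of the only free hydroxyl, a primary allylic alcohol.

Step 19
Reactants: 31 (4Z,6R,8S,10R)-13-acetoxy-8-(tert-butyldimethylsilyloxy)-1,1-(ethylenedioxy)germacra-4,7(11)-dien-12,6-olide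
Product: 32 (4Z,6R,8S,10R)-13-acetoxy-8-hydroxy-1-oxogermacra-4,7(11)-dien-12,6-olide
Conditions: 48% aq. HF, MeCN, 0 °C to rt
Reagents that add atoms: water, O
Why: Aqueous HF cleaves the secondary TBS ether and, being an aqueous acid, hydrolyses the dioxolane in the same operation, at a stage where the C6 oxygen is acylated and no longer prone to ionise and where no epoxide is yet present.

Step 20
Reactants: 32 (4Z,6R,8S,10R)-13-acetoxy-8-hydroxy-1-oxogermacra-4,7(11)-dien-12,6-olide
Product: 33 (4R,5S,6S,8S,10R)-13-acetoxy-4,5-epoxy-8-hydroxy-1-oxogermacr-7(11)-en-12,6-olide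
Conditions: VO(acac)2 (0.1 equiv), t-BuOOH (in decane, 1.5 equiv), CH2Cl2, 0 °C to rt
Reagents that add atoms: tert-butyl hydroperoxide, CC(C)(C)OO
Why: Hydroxyl-directed vanadium epoxidation of a bishomoallylic alcohol, expected to deliver oxygen to the inner face of C4=C5 because the C6 and C8 configurations place the C6–C5 bond and the C8–O bond on the same side of the planar butenolide when H8 eclipses C7=C11, which gives the 4R,5S cis-epoxide, whereas the outer face taken by a free peracid would give the 4S,5R isomer and the electron-poor C7=C11 bond is inert to this electrophilic oxidant.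

Step 21
Reactants: 33 (4R,5S,6S,8S,10R)-13-acetoxy-4,5-epoxy-8-hydroxy-1-oxogermacr-7(11)-en-12,6-olide; 34 tiglic acid
Product: 36 (4R,5S,6S,8S,10R)-13-acetoxy-4,5-epoxy-1-oxo-8-[(E)-2-methylbut-2-enoyloxy]germacr-7(11)-en-12,6-olide (CNP0229937.1), via mixed anhydride 35 (not isolated)
Conditions: 34, 2,4,6-trichlorobenzoyl chloride, Et3N, toluene, rt; then 33, 4-(dimethylamino)pyridine (DMAP), rt
Reagents that add atoms: none
Why: Yamaguchi esterification through the mixed anhydride acylates hindered secondary alcohols under mild conditions that the epoxide, the ketone with its α-centre and the allylic acetate should tolerate, and it avoids the ketene pathway by which tigloyl chloride and amine base can deconjugate the acyl group.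

**Compound list**

1 | (R)-2-methylsuccinic acid 4-methyl ester [(2R)-4-methoxy-2-methyl-4-oxobutanoic acid] | OC(=O)[C@H](C)CC(=O)OC | starting material
2 | methyl (3R)-4-(imidazol-1-yl)-3-methyl-4-oxobutanoate (acyl imidazole) | O=C([C@H](C)CC(=O)OC)n1ccnc1 | intermediate
3 | methyl (3R)-4-[methoxy(methyl)amino]-3-methyl-4-oxobutanoate | CON(C)C(=O)[C@H](C)CC(=O)OC | intermediate
4 | vinylmagnesium bromide | C=C[Mg]Br | starting material
5 | methyl (3R)-3-methyl-4-oxohex-5-enoate | C=CC(=O)[C@H](C)CC(=O)OC | intermediate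
6 | methyl (3R)-6-bromo-3-methyl-4-oxohexanoate | BrCCC(=O)[C@H](C)CC(=O)OC | intermediate
7 | methyl (3R)-3-[2-(2-bromoethyl)-1,3-dioxolan-2-yl]butanoate | BrCCC1(OCCO1)[C@H](C)CC(=O)OC | intermediate
8 | (3R)-3-[2-(2-bromoethyl)-1,3-dioxolan-2-yl]-N-methoxy-N-methylbutanamide | BrCCC1(OCCO1)[C@H](C)CC(=O)N(C)OC | intermediate
9 | 2,2-dimethyl-1,3-dioxan-5-one | CC1(C)OCC(=O)CO1 | starting material
10 | 5-(dibromomethylidene)-2,2-dimethyl-1,3-dioxane | CC1(C)OCC(=C(Br)Br)CO1 | intermediate
11 | bromo(2,2-dimethyl-1,3-dioxan-5-ylidene)methyllithium | [Li]C(Br)=C1COC(C)(C)OC1 | intermediate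
12 | (4R)-1-bromo-4-[2-(2-bromoethyl)-1,3-dioxolan-2-yl]-1-(2,2-dimethyl-1,3-dioxan-5-ylidene)pentan-2-one (C7 bromide, C8 ketone) | BrCCC1(OCCO1)[C@H](C)CC(=O)C(Br)=C1COC(C)(C)OC1 | intermediate
13 | (2S,4R)-1-bromo-4-[2-(2-bromoethyl)-1,3-dioxolan-2-yl]-1-(2,2-dimethyl-1,3-dioxan-5-ylidene)pentan-2-ol (8S,10R) | BrCCC1(OCCO1)[C@H](C)C[C@H](O)C(Br)=C1COC(C)(C)OC1 | intermediate
14 | tert-butyl{[(2S,4R)-1-bromo-4-[2-(2-bromoethyl)-1,3-dioxolan-2-yl]-1-(2,2-dimethyl-1,3-dioxan-5-ylidene)pentan-2-yl]oxy}dimethylsilane | BrCCC1(OCCO1)[C@H](C)C[C@H](O[Si](C)(C)C(C)(C)C)C(Br)=C1COC(C)(C)OC1 | intermediate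
15 | tert-butyl{[(2S,4R)-1-bromo-1-(2,2-dimethyl-1,3-dioxan-5-ylidene)-4-(2-ethenyl-1,3-dioxolan-2-yl)pentan-2-yl]oxy}dimethylsilane | C=CC1(OCCO1)[C@H](C)C[C@H](O[Si](C)(C)C(C)(C)C)C(Br)=C1COC(C)(C)OC1 | intermediate
16 | but-2-ynoic acid | CC#CC(=O)O | starting material
17 | 1-(imidazol-1-yl)but-2-yn-1-one (acyl imidazole) | CC#CC(=O)n1ccnc1 | intermediate
18 | N-methoxy-N-methylbut-2-ynamide | CC#CC(=O)N(C)OC | intermediate
19 | C7 alkenyllithium derived from 15 (lithium in place of bromine; 8S,10R) | C=CC1(OCCO1)[C@H](C)C[C@H](O[Si](C)(C)C(C)(C)C)C([Li])=C1COC(C)(C)OC1 | intermediate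
20 | (6S,8R)-6-[(tert-butyldimethylsilyl)oxy]-5-(2,2-dimethyl-1,3-dioxan-5-ylidene)-8-(2-ethenyl-1,3-dioxolan-2-yl)non-2-yn-4-one | C=CC1(OCCO1)[C@H](C)C[C@H](O[Si](C)(C)C(C)(C)C)C(=C1COC(C)(C)OC1)C(=O)C#CC | intermediate
21 | (4R,6S,8R)-6-[(tert-butyldimethylsilyl)oxy]-5-(2,2-dimethyl-1,3-dioxan-5-ylidene)-8-(2-ethenyl-1,3-dioxolan-2-yl)non-2-yn-4-ol (6R,8S,10R in plan locants) | C=CC1(OCCO1)[C@H](C)C[C@H](O[Si](C)(C)C(C)(C)C)C(=C1COC(C)(C)OC1)[C@H](O)C#CC | intermediate
22 | sodium alkenylalanate from 21: five-membered O–Al–C4=C5–C6 ring, two 2-methoxyethoxy groups on aluminium | C=CC1(OCCO1)[C@H](C)C[C@H](O[Si](C)(C)C(C)(C)C)C(=C1COC(C)(C)OC1)[C@@H]1O[Al-](OCCOC)(OCCOC)C(C)=C1.[Na+] | intermediate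
23 | (2Z,4R,6S,8R)-6-[(tert-butyldimethylsilyl)oxy]-5-(2,2-dimethyl-1,3-dioxan-5-ylidene)-8-(2-ethenyl-1,3-dioxolan-2-yl)-2-iodonon-2-en-4-ol | C=CC1(OCCO1)[C@H](C)C[C@H](O[Si](C)(C)C(C)(C)C)C(=C1COC(C)(C)OC1)[C@H](O)/C=C(/C)I | intermediate
24 | triethyl{[(2Z,4R,6S,8R)-6-[(tert-butyldimethylsilyl)oxy]-5-(2,2-dimethyl-1,3-dioxan-5-ylidene)-8-(2-ethenyl-1,3-dioxolan-2-yl)-2-iodonon-2-en-4-yl]oxy}silane (cyclisation precursor) | C=CC1(OCCO1)[C@H](C)C[C@H](O[Si](C)(C)C(C)(C)C)C(=C1COC(C)(C)OC1)[C@H](O[Si](CC)(CC)CC)/C=C(/C)I | intermediate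
25 | B-alkyl-9-BBN from 24 (boron on C3) | B1(C2CCCC1CCC2)CCC3(OCCO3)[C@H](C)C[C@H](O[Si](C)(C)C(C)(C)C)C(=C4COC(C)(C)OC4)[C@H](O[Si](CC)(CC)CC)/C=C(/C)I | intermediate
26 | (4Z,6R,8S,10R)-8-(tert-butyldimethylsilyloxy)-1,1-(ethylenedioxy)-12,13-(isopropylidenedioxy)-6-(triethylsilyloxy)germacra-4,7(11)-diene (ten-membered ring) | CC(C)(C)[Si](C)(C)O[C@H]1C[C@@H](C)C2(OCCO2)CC/C(C)=C\[C@@H](O[Si](CC)(CC)CC)C1=C1COC(C)(C)OC1 | intermediate
27 | (4Z,6R,8S,10R)-8-(tert-butyldimethylsilyloxy)-1,1-(ethylenedioxy)germacra-4,7(11)-diene-6,12,13-triol | CC(C)(C)[Si](C)(C)O[C@H]1C[C@@H](C)C2(OCCO2)CC/C(C)=C\[C@@H](O)C1=C(CO)CO | intermediate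
28 | (4Z,6R,8S,10R)-8-(tert-butyldimethylsilyloxy)-1,1-(ethylenedioxy)-6,13-dihydroxygermacra-4,7(11)-dien-12-al (CHO cis to C6) | CC(C)(C)[Si](C)(C)O[C@H]1C[C@@H](C)C2(OCCO2)CC/C(C)=C\[C@@H](O)/C1=C(/CO)C=O | intermediate
29 | lactol of 28 (12-hydroxy-6,12-epoxide, C12 epimers) | CC(C)(C)[Si](C)(C)O[C@H]1C[C@@H](C)C2(OCCO2)CC/C(C)=C\[C@H]2OC(O)C(CO)=C12 | intermediate
30 | (4Z,6R,8S,10R)-8-(tert-butyldimethylsilyloxy)-1,1-(ethylenedioxy)-13-hydroxygermacra-4,7(11)-dien-12,6-olide | CC(C)(C)[Si](C)(C)O[C@H]1C[C@@H](C)C2(OCCO2)CC/C(C)=C\[C@H]2OC(=O)C(CO)=C12 | intermediate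
31 | (4Z,6R,8S,10R)-13-acetoxy-8-(tert-butyldimethylsilyloxy)-1,1-(ethylenedioxy)germacra-4,7(11)-dien-12,6-olide | CC(C)(C)[Si](C)(C)O[C@H]1C[C@@H](C)C2(OCCO2)CC/C(C)=C\[C@H]2OC(=O)C(COC(C)=O)=C12 | intermediate
32 | (4Z,6R,8S,10R)-13-acetoxy-8-hydroxy-1-oxogermacra-4,7(11)-dien-12,6-olide | O[C@H]1C[C@@H](C)C(=O)CC/C(C)=C\[C@H]2OC(=O)C(COC(C)=O)=C12 | intermediate
33 | (4R,5S,6S,8S,10R)-13-acetoxy-4,5-epoxy-8-hydroxy-1-oxogermacr-7(11)-en-12,6-olide | O[C@H]1C[C@@H](C)C(=O)CC[C@@]2(C)O[C@H]2[C@H]2OC(=O)C(COC(C)=O)=C12 | intermediate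
34 | tiglic acid [(E)-2-methylbut-2-enoic acid] | C/C=C(\C)C(=O)O | starting material
35 | tiglic 2,4,6-trichlorobenzoic anhydride | C/C=C(\C)C(=O)OC(=O)c1c(Cl)cc(Cl)cc1Cl | intermediate
36 | (4R,5S,6S,8S,10R)-13-acetoxy-4,5-epoxy-1-oxo-8-[(E)-2-methylbut-2-enoyloxy]germacr-7(11)-en-12,6-olide (CNP0229937.1) | C/C=C(\C)C(=O)O[C@H]1C[C@@H](C)C(=O)CC[C@@]2(C)O[C@H]2[C@H]2OC(=O)C(COC(C)=O)=C12 | target

**Step count**

Total: 21 steps. Longest linear sequence: 19 steps (steps 1–4, 6–9, 11–21, from 1); steps 5 and 10 are side branches.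

**Steps most likely to fail**

Step 15 (macrocyclisation). Ring closure may lose to intermolecular coupling, protodeboronation or reduction of the alkenyl iodide, because a ten-membered ring is the hardest size to close and transmetalation is slow at high dilution. The fallback makes C3–C4 between two molecules and closes the ring at C6–C7 instead; it sets out from 15 and returns at 26. But-2-yn-1-ol is converted by the hydroalumination/iodination of step 13 into (Z)-3-iodobut-2-en-1-ol F1. Compound 15 is hydroborated with 9-BBN to the alkylborane F2, which is coupled with F1 (Pd(dppf)Cl2, AsPh3, Cs2CO3); the iodide should react far faster than the hindered tetrasubstituted bromide, giving the open-chain Z-allylic alcohol F3. Dess–Martin periodinane/NaHCO3 gives the Z-enal F4. An intramolecular Nozaki–Hiyama–Kishi reaction (CrCl2, catalytic NiCl2, DMSO, high dilution) joins C7 to C6 and should give the ten-membered carbinol F5 as a C6 mixture. Oxidation gives the cross-conjugated dienone F6, reduction with the (S)-oxazaborolidine and catecholborane should give the 6R alcohol F7, and TESOTf/2,6-lutidine converts it into 26.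

Step 20 (epoxidation). Oxygen delivery may fail or reach the wrong face: if the C8 hydroxyl is tied up as a transannular hemiketal with the C1 ketone, or sits too far from C4=C5 in the populated conformer, the vanadium reagent will not react, and any undirected attack takes the outer face. The fallback builds the epoxide by anti addition and inversion, which does not need the hydroxyl; it sets out from 32 and returns at 36. Compound 32 is esterified first under the conditions of step 21 to the 4Z-ene tiglate F8. NBS in aqueous 1,2-dimethoxyethane should form the bromonium ion on the outer face and admit water anti at C4, giving the bromohydrin F9. Ag2O then closes the epoxide from the C4 oxygen with inversion at C5, which places the oxygen on the inner face and gives 36.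

Step 17 (oxidative lactonisation). Chemoselectivity between the two primary allylic alcohols may be lost, so that the C13 alcohol is oxidised to the aldehyde alongside lactonisation. The fallback over-oxidises on purpose and then reduces; it sets out from 27 and returns at 30. Excess PhI(OAc)2 with TEMPO drives every molecule to the 13-oxo butenolide F10, and Luche reduction (NaBH4, CeCl3·7H2O, MeOH, −78 °C) of the aldehyde alone returns the alcohol 30.

**Further compounds**

F1 | step 15 | (Z)-3-iodobut-2-en-1-ol | C/C(I)=C/CO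
F2 | step 15 | B-alkyl-9-BBN from 15 (boron on C3) | B1(C2CCCC1CCC2)CCC3(OCCO3)[C@H](C)C[C@H](O[Si](C)(C)C(C)(C)C)C(Br)=C4COC(C)(C)OC4
F3 | step 15 | open-chain (4Z,8S,10R) allylic alcohol: C6 CH2OH, C7 bromide, C8 OTBS, C1 ketal | OC/C=C(/C)CCC1(OCCO1)[C@H](C)C[C@H](O[Si](C)(C)C(C)(C)C)C(Br)=C1COC(C)(C)OC1
F4 | step 15 | corresponding (4Z)-enal (C6 aldehyde) | O=C/C=C(/C)CCC1(OCCO1)[C@H](C)C[C@H](O[Si](C)(C)C(C)(C)C)C(Br)=C1COC(C)(C)OC1
F5 | step 15 | (4Z,8S,10R)-8-(tert-butyldimethylsilyloxy)-1,1-(ethylenedioxy)-12,13-(isopropylidenedioxy)germacra-4,7(11)-dien-6-ol (C6 epimers) | CC(C)(C)[Si](C)(C)O[C@H]1C[C@@H](C)C2(OCCO2)CC/C(C)=C\C(O)C1=C1COC(C)(C)OC1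
F6 | step 15 | (4Z,8S,10R)-8-(tert-butyldimethylsilyloxy)-1,1-(ethylenedioxy)-12,13-(isopropylidenedioxy)germacra-4,7(11)-dien-6-one | CC(C)(C)[Si](C)(C)O[C@H]1C[C@@H](C)C2(OCCO2)CC/C(C)=C\C(=O)C1=C1COC(C)(C)OC1
F7 | step 15 | (4Z,6R,8S,10R)-8-(tert-butyldimethylsilyloxy)-1,1-(ethylenedioxy)-12,13-(isopropylidenedioxy)germacra-4,7(11)-dien-6-ol | CC(C)(C)[Si](C)(C)O[C@H]1C[C@@H](C)C2(OCCO2)CC/C(C)=C\[C@@H](O)C1=C1COC(C)(C)OC1
F8 | step 20 | (4Z,6R,8S,10R)-13-acetoxy-1-oxo-8-[(E)-2-methylbut-2-enoyloxy]germacra-4,7(11)-dien-12,6-olide | C/C=C(\C)C(=O)O[C@H]1C[C@@H](C)C(=O)CC/C(C)=C\[C@H]2OC(=O)C(COC(C)=O)=C12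
F9 | step 20 | bromohydrin of F8: C5 bromide on the outer face, C4 tertiary alcohol on the inner face | C/C=C(\C)C(=O)O[C@H]1C[C@@H](C)C(=O)CC[C@@](C)(O)[C@H](Br)[C@H]2OC(=O)C(COC(C)=O)=C12
F10 | step 17 | (4Z,6R,8S,10R)-8-(tert-butyldimethylsilyloxy)-1,1-(ethylenedioxy)-13-oxogermacra-4,7(11)-dien-12,6-olide | CC(C)(C)[Si](C)(C)O[C@H]1C[C@@H](C)C2(OCCO2)CC/C(C)=C\[C@H]2OC(=O)C(C=O)=C12
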